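**Plan**
1. Eremophilane numbering: ring A = C1–C5 + C10, ring B = C5–C10, C11–C13 on C7. The enabling feature is the diene C9=C10–C1=C2, whose central atom C10 is the ring-fusion carbon next to quaternary C5. Cutting C9=C10 and C1=C2 opens both rings to a chain with an ethynyl group (C10≡C1) on C5, a vinyl end on C8 and an isobutenyl end on C3.
2. Further cuts: the C3–O ester (dienoic acid from (R)-2-methylbutanoic acid), C7–C11 (2-metallated allyl alcohol onto a C7 ketone), C7–C8 (alkoxyallylboration of a C7 aldehyde), C2–C3 (isobutenyl Grignard) and C4–C5 (Ireland–Claisen rearrangement of the propanoate of (Z)-3-methylpent-2-en-4-yn-1-ol, which brings the alkyne along).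
3. Forward: C4–C5, then C2–C3, hydroboration of the Claisen vinyl group to C7, then C7–C8 and C7–C11. Ring B and then ring A close in one metathesis cascade; C8 is oxidised to the dienone, C3 is unmasked and acylated last.
4. Stereochemistry: C4/C5 from the chair Claisen transition state under a chiral boron controller; C3 by Felkin–Anh addition next to C4; C8 by reagent-controlled syn-alkoxyallylboration, relayed to C7 by chelation-controlled addition and then erased by oxidation; C6' from the chiral pool.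

Key step: step 17

Assumption: the (4S,5S)-bromodiazaborolidine is taken as the enantiomer whose Z(O) boron enolate rearranges to the (2S,3S) acid 8; its mirror image, from the equally available (R,R)-diamine, would be used without other change if the sense of induction is the opposite.

**Step 1**
Reactants: 1 (2Z)-3-methylpent-2-en-4-yn-1-ol
Product: 3 (2Z)-3-methyl-5-(trimethylsilyl)pent-2-en-4-yn-1-ol, via bis-silyl ether 2 (not isolated)
Conditions: n-BuLi (2.1 equiv), THF, −78 → 0 °C; Me3SiCl (2.2 equiv), 0 °C → rt; 1 M aq. HCl, rt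
Reagents that add atoms: chlorotrimethylsilane, C[Si](C)(C)Cl
Why: Double deprotonation (alkoxide and acetylide), silylation at both sites and selective acidic hydrolysis of the labile O–Si bond is the standard C-silylation of an alkynol, and it masks the alkyne for the boron and organometallic steps ahead.

**Step 2**
Reactants: 3 (2Z)-3-methyl-5-(trimethylsilyl)pent-2-en-4-yn-1-ol; 4 propanoyl chloride
Product: 5 (2Z)-3-methyl-5-(trimethylsilyl)pent-2-en-4-yn-1-yl propanoate
Conditions: Et3N, DMAP (cat.), CH2Cl2, 0 °C → rt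
Reagents that add atoms: none
Why: DMAP-catalysed acylation of a primary allylic alcohol with an acid chloride should proceed without touching the Z-enyne.

**Step 3**
Reactants: 5 (2Z)-3-methyl-5-(trimethylsilyl)pent-2-en-4-yn-1-yl propanoate
Product: 8 (2S,3S)-2,3-dimethyl-3-[(trimethylsilyl)ethynyl]pent-4-enoic acid, via boron ketene acetal 6 (not isolated), via acyloxyborane 7 (not isolated)
Conditions: (4S,5S)-2-bromo-4,5-diphenyl-1,3-bis{[3,5-bis(trifluoromethyl)phenyl]sulfonyl}-1,3,2-diazaborolidine (1.2 equiv, prepared beforehand from the bis-sulfonamide and BBr3), i-Pr2NEt, CH2Cl2, −78 °C; then −20 → 4 °C; aqueous work-up at pH 3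
Reagents that add atoms: none
Why: Enantioselective Ireland–Claisen rearrangement of a boron ester enolate: amine-promoted enolisation in CH2Cl2 should give the Z(O) ketene acetal, which rearranges through a chair with both methyl groups equatorial and the slim alkynyl group axial, so that the 2,3-syn-dimethyl relation (C4 and C5) follows from the two double-bond geometries and the absolute sense from the C2-symmetric sulfonamide ligand on boron.

**Step 4**
Reactants: 8 (2S,3S)-2,3-dimethyl-3-[(trimethylsilyl)ethynyl]pent-4-enoic acid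
Product: 9 (2S,3S)-2,3-dimethyl-3-[(trimethylsilyl)ethynyl]pent-4-en-1-ol
Conditions: LiAlH4, Et2O, 0 °C → rt; Na2SO4·10H2O
Reagents that add atoms: none
Why: Hydride reduction of a carboxylic acid to the primary alcohol leaves the isolated alkene, the silyl alkyne and both stereocentres untouched.

**Step 5**
Reactants: 9 (2S,3S)-2,3-dimethyl-3-[(trimethylsilyl)ethynyl]pent-4-en-1-ol
Product: 10 (2S,3S)-2,3-dimethyl-3-[(trimethylsilyl)ethynyl]pent-4-enal
Conditions: Dess–Martin periodinane, NaHCO3, CH2Cl2, 0 °C → rt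
Reagents that add atoms: none
Why: Buffered Dess–Martin oxidation should give the aldehyde without epimerising the α-stereocentre, which is shielded by the neighbouring quaternary carbon.

**Step 6**
Reactants: 10 (2S,3S)-2,3-dimethyl-3-[(trimethylsilyl)ethynyl]pent-4-enal; 11 1-bromo-2-methylprop-1-ene
Product: 12 (4S,5S,6S)-2,5,6-trimethyl-6-[(trimethylsilyl)ethynyl]octa-2,7-dien-4-ol
Conditions: 11, Mg, THF, 45 °C; then 10, THF, −78 °C; sat. aq. NH4Cl
Reagents that add atoms: none
Why: Grignard addition under Felkin–Anh control, with the quaternary C5 anti to the incoming nucleophile and the C4 methyl group beside the carbonyl oxygen, should deliver the 3,4-syn carbinol, that is (3S) in eremophilane numbering.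

**Step 7**
Reactants: 12 (4S,5S,6S)-2,5,6-trimethyl-6-[(trimethylsilyl)ethynyl]octa-2,7-dien-4-ol
Product: 13 tert-butyl(dimethyl){[(4S,5S,6S)-2,5,6-trimethyl-6-[(trimethylsilyl)ethynyl]octa-2,7-dien-4-yl]oxy}silane
Conditions: t-BuMe2SiOTf, 2,6-lutidine, CH2Cl2, −78 → 0 °C
Reagents that add atoms: tert-butyldimethylsilyl trifluoromethanesulfonate, CC(C)(C)[Si](C)(C)OS(=O)(=O)C(F)(F)F
Why: Silyl triflate with a hindered pyridine base is the standard silylation of a hindered secondary alcohol and gives an ether that survives all steps up to the end game.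

**Step 8**
Reactants: 13 tert-butyl(dimethyl){[(4S,5S,6S)-2,5,6-trimethyl-6-[(trimethylsilyl)ethynyl]octa-2,7-dien-4-yl]oxy}silane
Product: 15 (3S,4S,5S)-5-[(tert-butyldimethylsilyl)oxy]-3,4,7-trimethyl-3-[(trimethylsilyl)ethynyl]oct-6-en-1-ol, via alkylborane 14 (not isolated)
Conditions: 9-BBN (1.5 equiv), THF, 0 °C → rt; then 30% H2O2, 3 M aq. NaOAc, 0 °C → rt
Reagents that add atoms: hydrogen peroxide, OO
Why: Anti-Markovnikov hydroboration with 9-BBN should select the monosubstituted alkene over the trisubstituted alkene and the silyl-capped alkyne, and buffered peroxide oxidation of the C–B bond then gives the C7 alcohol.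

**Step 9**
Reactants: 15 (3S,4S,5S)-5-[(tert-butyldimethylsilyl)oxy]-3,4,7-trimethyl-3-[(trimethylsilyl)ethynyl]oct-6-en-1-ol
Product: 16 (3S,4S,5S)-5-[(tert-butyldimethylsilyl)oxy]-3,4,7-trimethyl-3-[(trimethylsilyl)ethynyl]oct-6-enal
Conditions: Dess–Martin periodinane, NaHCO3, CH2Cl2, 0 °C → rt
Reagents that add atoms: none
Why: Dess–Martin oxidation of a primary alcohol to the aldehyde is compatible with the silyl ether, the alkene and the silyl alkyne.

**Step 10**
Reactants: 17 prop-2-en-1-ol; 18 1-(chloromethyl)-4-methoxybenzene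
Product: 19 1-methoxy-4-[(prop-2-en-1-yloxy)methyl]benzene (allyl 4-methoxybenzyl ether)
Conditions: NaH, Bu4NI (cat.), THF/DMF, 0 °C → rt
Reagents that add atoms: none
Why: Williamson ether synthesis of a primary alkoxide with a benzylic chloride.

**Step 11**
Reactants: 16 (3S,4S,5S)-5-[(tert-butyldimethylsilyl)oxy]-3,4,7-trimethyl-3-[(trimethylsilyl)ethynyl]oct-6-enal; 19 allyl 4-methoxybenzyl ether
Product: 21 (3S,4S,6S,7S,8S)-8-[(tert-butyldimethylsilyl)oxy]-3-[(4-methoxybenzyl)oxy]-6,7,10-trimethyl-6-[(trimethylsilyl)ethynyl]undeca-1,9-dien-4-ol, via borinate 20 (not isolated)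
Conditions: 19 (2 equiv), s-BuLi, THF, −78 °C; (+)-Ipc2BOMe, −78 °C; BF3·OEt2; then 16, −78 °C; HOCH2CH2NH2, rt
Reagents that add atoms: none
Why: Alkoxyallylboration with a diisopinocampheylborane (Brown-type allylboration): the Z-configured γ-alkoxyallyl borane should react through a chair to give the syn adduct, and the isopinocampheyl groups derived from (−)-α-pinene direct attack to the re face of the aldehyde, which sets (7S,8S) in eremophilane numbering, C8 being the control element for the next C–C bond.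

**Step 12**
Reactants: 21 (3S,4S,6S,7S,8S)-8-[(tert-butyldimethylsilyl)oxy]-3-[(4-methoxybenzyl)oxy]-6,7,10-trimethyl-6-[(trimethylsilyl)ethynyl]undeca-1,9-dien-4-ol
Product: 22 (3S,6S,7S,8S)-8-[(tert-butyldimethylsilyl)oxy]-3-[(4-methoxybenzyl)oxy]-6,7,10-trimethyl-6-[(trimethylsilyl)ethynyl]undeca-1,9-dien-4-one
Conditions: Dess–Martin periodinane, NaHCO3, CH2Cl2, 0 °C
Reagents that add atoms: none
Why: Buffered Dess–Martin oxidation gives the α-alkoxy ketone under neutral conditions, which is used at once because C8–H is activated by the carbonyl and the vinyl group.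

**Step 13**
Reactants: 22 (3S,6S,7S,8S)-8-[(tert-butyldimethylsilyl)oxy]-3-[(4-methoxybenzyl)oxy]-6,7,10-trimethyl-6-[(trimethylsilyl)ethynyl]undeca-1,9-dien-4-one; 23 2-bromoprop-2-en-1-ol
Product: 24 (3S,5S,6S,7S)-7-[(tert-butyldimethylsilyl)oxy]-3-{(1S)-1-[(4-methoxybenzyl)oxy]prop-2-en-1-yl}-5,6,9-trimethyl-2-methylidene-5-[(trimethylsilyl)ethynyl]dec-8-ene-1,3-diol
Conditions: 23 (3 equiv), t-BuLi (3 equiv per 23), Et2O, −78 → 0 °C; MgBr2·OEt2, −78 °C; then 22, Et2O/CH2Cl2, −78 °C; sat. aq. NH4Cl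
Reagents that add atoms: none
Why: Chelation-controlled (Cram-chelate) addition of a 2-metallated allyl alkoxide: magnesium bridges the C7 carbonyl and the C8 ether oxygen, the nucleophile enters from the face of C8–H opposite to the vinyl group and sets (7S), and the unprotected dianion resists β-elimination and gives the C13 alcohol directly.

**Step 14**
Reactants: 24 (3S,5S,6S,7S)-7-[(tert-butyldimethylsilyl)oxy]-3-{(1S)-1-[(4-methoxybenzyl)oxy]prop-2-en-1-yl}-5,6,9-trimethyl-2-methylidene-5-[(trimethylsilyl)ethynyl]dec-8-ene-1,3-diol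
Product: 25 (3S,5S,6S,7S)-7-[(tert-butyldimethylsilyl)oxy]-5-ethynyl-3-{(1S)-1-[(4-methoxybenzyl)oxy]prop-2-en-1-yl}-5,6,9-trimethyl-2-methylidenedec-8-ene-1,3-diol
Conditions: K2CO3, MeOH, rt
Reagents that add atoms: none
Why: Base-catalysed methanolysis cleaves the alkynyl C–Si bond selectively and leaves the silyl ether and the benzylic ether in place, and it is done before an acetate is present.

**Step 15**
Reactants: 25 (3S,5S,6S,7S)-7-[(tert-butyldimethylsilyl)oxy]-5-ethynyl-3-{(1S)-1-[(4-methoxybenzyl)oxy]prop-2-en-1-yl}-5,6,9-trimethyl-2-methylidenedec-8-ene-1,3-diol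
Product: 26 (3S,5S,6S,7S)-7-[(tert-butyldimethylsilyl)oxy]-5-ethynyl-3-hydroxy-3-{(1S)-1-[(4-methoxybenzyl)oxy]prop-2-en-1-yl}-5,6,9-trimethyl-2-methylidenedec-8-en-1-yl acetate
Conditions: Ac2O (1.2 equiv), pyridine, CH2Cl2, 0 °C
Reagents that add atoms: acetic anhydride, CC(=O)OC(C)=O
Why: Acetylation should take place only at the primary allylic C13 hydroxyl, the tertiary C7 hydroxyl being too hindered to react under these conditions.

**Step 16**
Reactants: 26 (3S,5S,6S,7S)-7-[(tert-butyldimethylsilyl)oxy]-5-ethynyl-3-hydroxy-3-{(1S)-1-[(4-methoxybenzyl)oxy]prop-2-en-1-yl}-5,6,9-trimethyl-2-methylidenedec-8-en-1-yl acetate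
Product: 27 (3S,5S,6S,7S)-7-[(tert-butyldimethylsilyl)oxy]-5-ethynyl-3-hydroxy-3-[(1S)-1-hydroxyprop-2-en-1-yl]-5,6,9-trimethyl-2-methylidenedec-8-en-1-yl acetate
Conditions: DDQ, CH2Cl2/pH 7 phosphate buffer (10:1), 0 °C
Reagents that add atoms: none
Why: Oxidative cleavage of a 4-methoxybenzyl ether by DDQ in buffered wet CH2Cl2 (hydride abstraction, then hydrolysis of the oxocarbenium ion) is neutral and should spare the silyl ether, the acetate, the alkyne and the alkenes.

**Step 17**
Reactants: 27 (3S,5S,6S,7S)-7-[(tert-butyldimethylsilyl)oxy]-5-ethynyl-3-hydroxy-3-[(1S)-1-hydroxyprop-2-en-1-yl]-5,6,9-trimethyl-2-methylidenedec-8-en-1-yl acetate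
Product: 28 (3S,4S,5S,7S,8S)-13-acetoxy-3-[(tert-butyldimethylsilyl)oxy]eremophila-1,9,11-triene-7,8-diol
Conditions: RuCl2(=CHPh)(H2IMes)(PCy3) (second-generation Grubbs catalyst, 10 mol%), 1,4-benzoquinone (10 mol%), CH2Cl2 (2 mM), 40 °C
Reagents that add atoms: none
Why: Tandem ene–yne–ene ring-closing metathesis: the catalyst should first exchange its benzylidene for the C9 alkylidene at the only monosubstituted alkene, add in [2+2] fashion across the C10≡C1 triple bond and open the ruthenacyclobutene to the C1 vinylcarbene, which then closes onto the C2 alkene and leaves as the isopropylidene complex (isobutene after turnover). The closest known reaction type is the dienyne ring-closing metathesis that turns acyclic dienynes into fused bicyclic 1,3-dienes. Ring B arises by 6-exo attack of the C9 carbene on the alkyne (C9=C10) and ring A by six-membered ring-closing alkene metathesis of the C1 carbene with C2 (C1=C2). No stereocentre is formed, and C3, C4, C5, C7 and C8 are carried through unchanged. The step needs the carbene to start at C9 and not at C2, at the alkyne or at the C11 methylidene group; this is secured by a terminal, hydroxyl-flanked C9 vinyl group set against a trisubstituted C2 alkene, a hindered 1,1-disubstituted C11=C12 alkene and an alkyne on a quaternary carbon, by high dilution, and by the ring sizes of the alternative first closures (eight-membered for C9 with C2, four-membered for C9 with C12). Quaternary C5 carries all three reacting arms, so both closures gain from gem-disubstitution.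

**Step 18**
Reactants: 28 (3S,4S,5S,7S,8S)-13-acetoxy-3-[(tert-butyldimethylsilyl)oxy]eremophila-1,9,11-triene-7,8-diol
Product: 29 (3S,4S,5S,7S)-13-acetoxy-3-[(tert-butyldimethylsilyl)oxy]-7-hydroxyeremophila-1,9,11-trien-8-one
Conditions: MnO2 (activated, excess), CH2Cl2, rt
Reagents that add atoms: none
Why: MnO2 oxidises only the allylic secondary C8 alcohol to the linear dienone, leaves the tertiary C7 hydroxyl alone and removes the auxiliary C8 stereocentre.

**Step 19**
Reactants: 29 (3S,4S,5S,7S)-13-acetoxy-3-[(tert-butyldimethylsilyl)oxy]-7-hydroxyeremophila-1,9,11-trien-8-one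
Product: 30 (3S,4S,5S,7S)-13-acetoxy-3,7-dihydroxyeremophila-1,9,11-trien-8-one
Conditions: HF·pyridine, pyridine, THF, 0 °C → rt
Reagents that add atoms: none
Why: Buffered HF·pyridine cleaves the silyl ether under non-basic conditions, which avoids acetyl migration and base-induced damage to the α-hydroxy dienone.

**Step 20**
Reactants: 31 (2R)-2-methylbutanoic acid
Product: 32 (2R)-2-methylbutan-1-ol
Conditions: LiAlH4, Et2O, 0 °C → rt; Na2SO4·10H2O
Reagents that add atoms: none
Why: Hydride reduction of the acid to the primary alcohol does not affect the α-stereocentre.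

**Step 21**
Reactants: 32 (2R)-2-methylbutan-1-ol
Product: 34 (2E,4R)-2,4-dimethylhex-2-enal, via aldehyde 33 (not isolated)
Conditions: PhI(OAc)2, TEMPO (10 mol%), NaHCO3, CH2Cl2, rt; then Ph3P=C(CH3)CHO, 40 °C
Reagents that add atoms: 2-(triphenylphosphoranylidene)propanal, CC(C=O)=P(c1ccccc1)(c1ccccc1)c1ccccc1
Why: Nitroxyl-catalysed oxidation followed in the same flask by Wittig olefination with a stabilised formyl ylide should give the (E)-enal, the labile α-chiral aldehyde being trapped without isolation to limit epimerisation.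

**Step 22**
Reactants: 34 (2E,4R)-2,4-dimethylhex-2-enal
Product: 35 ethyl (2E,4E,6R)-4,6-dimethylocta-2,4-dienoate
Conditions: (EtO)2P(O)CH2CO2Et, NaH, THF, 0 °C → rt
Reagents that add atoms: triethyl phosphonoacetate, CCOC(=O)CP(=O)(OCC)OCC
Why: Horner–Wadsworth–Emmons olefination of an enal with a stabilised phosphonate anion gives the (E)-configured new double bond.

**Step 23**
Reactants: 35 ethyl (2E,4E,6R)-4,6-dimethylocta-2,4-dienoate
Product: 36 (2E,4E,6R)-4,6-dimethylocta-2,4-dienoic acid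
Conditions: LiOH·H2O, THF/MeOH/H2O, rt; then 1 M HCl
Reagents that add atoms: lithium hydroxide, [Li+].[OH-]
Why: Saponification of the ethyl ester, the C6 hydrogen being too weakly acidic to epimerise under these conditions.

**Step 24**
Reactants: 36 (2E,4E,6R)-4,6-dimethylocta-2,4-dienoic acid; 30 (3S,4S,5S,7S)-13-acetoxy-3,7-dihydroxyeremophila-1,9,11-trien-8-one
Product: 38 (3S,4S,5S,7S)-13-acetoxy-7-hydroxy-8-oxoeremophila-1,9,11-trien-3-yl (2E,4E,6R)-4,6-dimethylocta-2,4-dienoate (CNP0160850.1), via mixed anhydride 37 (not isolated)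
Conditions: 36, 2,4,6-Cl3C6H2COCl, Et3N, toluene, rt; then 30, DMAP, toluene, rt
Reagents that add atoms: none
Why: Yamaguchi esterification through the mixed anhydride should acylate the secondary allylic C3 hydroxyl in preference to the hindered tertiary C7 hydroxyl.

**Compound list**
1 | (2Z)-3-methylpent-2-en-4-yn-1-ol | C#C/C(C)=C\CO | starting material
2 | trimethyl{[(2Z)-3-methyl-5-(trimethylsilyl)pent-2-en-4-yn-1-yl]oxy}silane | C[Si](C)(C)C#C/C(C)=C\CO[Si](C)(C)C | intermediate
3 | (2Z)-3-methyl-5-(trimethylsilyl)pent-2-en-4-yn-1-ol | C[Si](C)(C)C#C/C(C)=C\CO | intermediate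
4 | propanoyl chloride | CCC(=O)Cl | starting material
5 | (2Z)-3-methyl-5-(trimethylsilyl)pent-2-en-4-yn-1-yl propanoate | CCC(=O)OC/C=C(C)\C#C[Si](C)(C)C | intermediate
6 | Z(O) boron ketene acetal of 5 (methyl cis to O–B; boron in the (4S,5S)-4,5-diphenyl-1,3-bis(arylsulfonyl)-1,3,2-diazaborolidine ring) | C/C=C(\OB1N(S(=O)(=O)c2cc(cc(c2)C(F)(F)F)C(F)(F)F)[C@@H](c2ccccc2)[C@H](c2ccccc2)N1S(=O)(=O)c1cc(cc(c1)C(F)(F)F)C(F)(F)F)OC/C=C(C)\C#C[Si](C)(C)C | intermediate
7 | (4S,5S)-diazaborolidin-2-yl (2S,3S)-2,3-dimethyl-3-[(trimethylsilyl)ethynyl]pent-4-enoate (acyloxyborane) | C=C[C@](C)(C#C[Si](C)(C)C)[C@H](C)C(=O)OB1N(S(=O)(=O)c2cc(cc(c2)C(F)(F)F)C(F)(F)F)[C@@H](c2ccccc2)[C@H](c2ccccc2)N1S(=O)(=O)c1cc(cc(c1)C(F)(F)F)C(F)(F)F | intermediate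
8 | (2S,3S)-2,3-dimethyl-3-[(trimethylsilyl)ethynyl]pent-4-enoic acid | C=C[C@](C)(C#C[Si](C)(C)C)[C@H](C)C(=O)O | intermediate
9 | (2S,3S)-2,3-dimethyl-3-[(trimethylsilyl)ethynyl]pent-4-en-1-ol | C=C[C@](C)(C#C[Si](C)(C)C)[C@H](C)CO | intermediate
10 | (2S,3S)-2,3-dimethyl-3-[(trimethylsilyl)ethynyl]pent-4-enal | C=C[C@](C)(C#C[Si](C)(C)C)[C@H](C)C=O | intermediate
11 | 1-bromo-2-methylprop-1-ene | CC(C)=CBr | starting material
12 | (4S,5S,6S)-2,5,6-trimethyl-6-[(trimethylsilyl)ethynyl]octa-2,7-dien-4-ol | C=C[C@](C)(C#C[Si](C)(C)C)[C@H](C)[C@@H](O)C=C(C)C | intermediate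
13 | tert-butyl(dimethyl){[(4S,5S,6S)-2,5,6-trimethyl-6-[(trimethylsilyl)ethynyl]octa-2,7-dien-4-yl]oxy}silane | C=C[C@](C)(C#C[Si](C)(C)C)[C@H](C)[C@@H](O[Si](C)(C)C(C)(C)C)C=C(C)C | intermediate
14 | B-alkyl-9-borabicyclo[3.3.1]nonane from 13 (boron on the former vinyl terminus, C7) | C1CCC2CCCC1B2CC[C@](C)(C#C[Si](C)(C)C)[C@H](C)[C@@H](O[Si](C)(C)C(C)(C)C)C=C(C)C | intermediate
15 | (3S,4S,5S)-5-[(tert-butyldimethylsilyl)oxy]-3,4,7-trimethyl-3-[(trimethylsilyl)ethynyl]oct-6-en-1-ol | OCC[C@](C)(C#C[Si](C)(C)C)[C@H](C)[C@@H](O[Si](C)(C)C(C)(C)C)C=C(C)C | intermediate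
16 | (3S,4S,5S)-5-[(tert-butyldimethylsilyl)oxy]-3,4,7-trimethyl-3-[(trimethylsilyl)ethynyl]oct-6-enal | O=CC[C@](C)(C#C[Si](C)(C)C)[C@H](C)[C@@H](O[Si](C)(C)C(C)(C)C)C=C(C)C | intermediate
17 | prop-2-en-1-ol | C=CCO | starting material
18 | 1-(chloromethyl)-4-methoxybenzene | COc1ccc(CCl)cc1 | starting material
19 | 1-methoxy-4-[(prop-2-en-1-yloxy)methyl]benzene | C=CCOCc1ccc(OC)cc1 | intermediate
20 | bis(isopinocampheyl)borinate of 21 (O–B on C4 of the undecadienol) | C=C[C@H](OCc1ccc(OC)cc1)[C@@H](OB([C@H]1C[C@H]2C[C@@H]([C@@H]1C)C2(C)C)[C@H]1C[C@H]2C[C@@H]([C@@H]1C)C2(C)C)C[C@](C)(C#C[Si](C)(C)C)[C@H](C)[C@@H](O[Si](C)(C)C(C)(C)C)C=C(C)C | intermediate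
21 | (3S,4S,6S,7S,8S)-8-[(tert-butyldimethylsilyl)oxy]-3-[(4-methoxybenzyl)oxy]-6,7,10-trimethyl-6-[(trimethylsilyl)ethynyl]undeca-1,9-dien-4-ol | C=C[C@H](OCc1ccc(OC)cc1)[C@@H](O)C[C@](C)(C#C[Si](C)(C)C)[C@H](C)[C@@H](O[Si](C)(C)C(C)(C)C)C=C(C)C | intermediate
22 | (3S,6S,7S,8S)-8-[(tert-butyldimethylsilyl)oxy]-3-[(4-methoxybenzyl)oxy]-6,7,10-trimethyl-6-[(trimethylsilyl)ethynyl]undeca-1,9-dien-4-one | C=C[C@H](OCc1ccc(OC)cc1)C(=O)C[C@](C)(C#C[Si](C)(C)C)[C@H](C)[C@@H](O[Si](C)(C)C(C)(C)C)C=C(C)C | intermediate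
23 | 2-bromoprop-2-en-1-ol | C=C(Br)CO | starting material
24 | (3S,5S,6S,7S)-7-[(tert-butyldimethylsilyl)oxy]-3-{(1S)-1-[(4-methoxybenzyl)oxy]prop-2-en-1-yl}-5,6,9-trimethyl-2-methylidene-5-[(trimethylsilyl)ethynyl]dec-8-ene-1,3-diol | C=C(CO)[C@@](O)(C[C@](C)(C#C[Si](C)(C)C)[C@H](C)[C@@H](O[Si](C)(C)C(C)(C)C)C=C(C)C)[C@@H](OCc1ccc(OC)cc1)C=C | intermediate
25 | (3S,5S,6S,7S)-7-[(tert-butyldimethylsilyl)oxy]-5-ethynyl-3-{(1S)-1-[(4-methoxybenzyl)oxy]prop-2-en-1-yl}-5,6,9-trimethyl-2-methylidenedec-8-ene-1,3-diol | C=C(CO)[C@@](O)(C[C@](C)(C#C)[C@H](C)[C@@H](O[Si](C)(C)C(C)(C)C)C=C(C)C)[C@@H](OCc1ccc(OC)cc1)C=C | intermediate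
26 | (3S,5S,6S,7S)-7-[(tert-butyldimethylsilyl)oxy]-5-ethynyl-3-hydroxy-3-{(1S)-1-[(4-methoxybenzyl)oxy]prop-2-en-1-yl}-5,6,9-trimethyl-2-methylidenedec-8-en-1-yl acetate | C=C(COC(C)=O)[C@@](O)(C[C@](C)(C#C)[C@H](C)[C@@H](O[Si](C)(C)C(C)(C)C)C=C(C)C)[C@@H](OCc1ccc(OC)cc1)C=C | intermediate
27 | (3S,5S,6S,7S)-7-[(tert-butyldimethylsilyl)oxy]-5-ethynyl-3-hydroxy-3-[(1S)-1-hydroxyprop-2-en-1-yl]-5,6,9-trimethyl-2-methylidenedec-8-en-1-yl acetate (metathesis precursor) | C=C(COC(C)=O)[C@@](O)(C[C@](C)(C#C)[C@H](C)[C@@H](O[Si](C)(C)C(C)(C)C)C=C(C)C)[C@@H](O)C=C | intermediate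
28 | (3S,4S,5S,7S,8S)-13-acetoxy-3-[(tert-butyldimethylsilyl)oxy]eremophila-1,9,11-triene-7,8-diol | C=C(COC(C)=O)[C@@]1(O)C[C@]2(C)C(=C[C@@H]1O)C=C[C@H](O[Si](C)(C)C(C)(C)C)[C@H]2C | intermediate
29 | (3S,4S,5S,7S)-13-acetoxy-3-[(tert-butyldimethylsilyl)oxy]-7-hydroxyeremophila-1,9,11-trien-8-one | C=C(COC(C)=O)[C@@]1(O)C[C@]2(C)C(=CC1=O)C=C[C@H](O[Si](C)(C)C(C)(C)C)[C@H]2C | intermediate
30 | (3S,4S,5S,7S)-13-acetoxy-3,7-dihydroxyeremophila-1,9,11-trien-8-one | C=C(COC(C)=O)[C@@]1(O)C[C@]2(C)C(=CC1=O)C=C[C@H](O)[C@H]2C | intermediate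
31 | (2R)-2-methylbutanoic acid | CC[C@@H](C)C(=O)O | starting material
32 | (2R)-2-methylbutan-1-ol | CC[C@@H](C)CO | intermediate
33 | (2R)-2-methylbutanal | CC[C@@H](C)C=O | intermediate
34 | (2E,4R)-2,4-dimethylhex-2-enal | CC[C@@H](C)/C=C(\C)C=O | intermediate
35 | ethyl (2E,4E,6R)-4,6-dimethylocta-2,4-dienoate | CCOC(=O)/C=C/C(C)=C/[C@H](C)CC | intermediate
36 | (2E,4E,6R)-4,6-dimethylocta-2,4-dienoic acid | OC(=O)/C=C/C(C)=C/[C@H](C)CC | intermediate
37 | (2E,4E,6R)-4,6-dimethylocta-2,4-dienoic 2,4,6-trichlorobenzoic anhydride | O=C(OC(=O)/C=C/C(C)=C/[C@H](C)CC)c1c(Cl)cc(Cl)cc1Cl | intermediate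
38 | (3S,4S,5S,7S)-13-acetoxy-7-hydroxy-8-oxoeremophila-1,9,11-trien-3-yl (2E,4E,6R)-4,6-dimethylocta-2,4-dienoate (CNP0160850.1) | C=C(COC(C)=O)[C@@]1(O)C[C@]2(C)C(=CC1=O)C=C[C@H](OC(=O)/C=C/C(C)=C/[C@H](C)CC)[C@H]2C | target

**Step count**
Total: 24 steps (19 on the main line, 1 for ether 19, 4 for acid 36).
Longest linear sequence: 19 steps (steps 1–9, 11–19 and 24).

**Steps most likely to fail, with fallbacks**

Step 17 (metathesis cascade). Ruthenium hydride species formed from the catalyst may isomerise the unprotected C8 allylic alcohol to the ethyl ketone, or the free diol may slow turnover so that intermolecular enyne metathesis takes over. The cascade is then moved one stage back. PMB ether 26 is exposed to the same catalyst (CH2Cl2, 40 °C, high dilution) and should give (3S,4S,5S,7S,8S)-13-acetoxy-3-[(tert-butyldimethylsilyl)oxy]-8-[(4-methoxybenzyl)oxy]eremophila-1,9,11-trien-7-ol F1. DDQ in buffered wet CH2Cl2 then frees the C8 hydroxyl, and the route is rejoined at 28.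

Step 13 (addition to the α-alkoxy ketone). Proton transfer from the doubly activated C8–H to the basic vinyl metal (enolisation, then migration of the vinyl double bond into conjugation or loss of the C8 configuration) may outrun carbonyl addition, and the facial selectivity would then erode as well. The C7–C11 bond is then made by aldol addition of an acrylate α-anion equivalent instead of a vinyl metal. Starting from ketone 22, the lithium enolate of ethyl 3-(dimethylamino)propanoate (LiN(iPr)2, THF, −78 °C), a far weaker base, should add to the chelated ketone from the same face and give the ethyl 2-[(dimethylamino)methyl]-3-hydroxy ester adduct F2 (both C11 epimers). N-Methylation with MeI gives the trimethylammonium iodide F3, and DBU-induced elimination of trimethylamine gives the α-methylene ester F4. Reduction with i-Bu2AlH (CH2Cl2, −78 °C) turns the ester into the allylic alcohol and rejoins the route at diol 24.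

Step 3 (enantioselective Ireland–Claisen rearrangement). The boron controller may discriminate poorly between the enantiotopic faces of the enynyl ester, or the rearrangement to the quaternary centre may be too slow at the low temperature the boron enolate tolerates. The absolute configuration is then secured by separation instead of induction. Starting from ester 5, LiN(iPr)2 and Me3SiCl in THF/DMPU give the (Z)-trimethylsilyl ketene acetal F5. On warming to rt it should rearrange through the same chair to the racemic syn trimethylsilyl ester F6. Hydrolysis gives acid 8 together with its enantiomer, (2R,3R)-2,3-dimethyl-3-[(trimethylsilyl)ethynyl]pent-4-enoic acid F7. Coupling of the mixture with (S)-4-benzyloxazolidin-2-one (DCC, DMAP, CH2Cl2) gives (4S)-4-benzyl-3-[(2S,3S)-2,3-dimethyl-3-[(trimethylsilyl)ethynyl]pent-4-enoyl]oxazolidin-2-one F8 and its (2R,3R)-acyl diastereomer F9, which are separated by chromatography. LiBH4 (Et2O, 0 °C) reduces F8, releases the auxiliary and gives alcohol 9, where the route is rejoined.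

**Further compounds**
F1 | step 17 | (3S,4S,5S,7S,8S)-13-acetoxy-3-[(tert-butyldimethylsilyl)oxy]-8-[(4-methoxybenzyl)oxy]eremophila-1,9,11-trien-7-ol | C=C(COC(C)=O)[C@@]1(O)C[C@]2(C)C(=C[C@@H]1OCc1ccc(OC)cc1)C=C[C@H](O[Si](C)(C)C(C)(C)C)[C@H]2C
F2 | step 13 | ethyl 2-[(dimethylamino)methyl]-3-hydroxy ester adduct of 22 (tertiary C7 alcohol bearing CH(CH2NMe2)CO2Et, both C11 epimers) | CCOC(=O)C(CN(C)C)[C@@](O)(C[C@](C)(C#C[Si](C)(C)C)[C@H](C)[C@@H](O[Si](C)(C)C(C)(C)C)C=C(C)C)[C@@H](OCc1ccc(OC)cc1)C=C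
F3 | step 13 | trimethylammonium iodide of F2 | CCOC(=O)C(C[N+](C)(C)C)[C@@](O)(C[C@](C)(C#C[Si](C)(C)C)[C@H](C)[C@@H](O[Si](C)(C)C(C)(C)C)C=C(C)C)[C@@H](OCc1ccc(OC)cc1)C=C.[I-]
F4 | step 13 | ethyl 2-methylidene ester corresponding to diol 24 (C13 as CO2Et) | CCOC(=O)C(=C)[C@@](O)(C[C@](C)(C#C[Si](C)(C)C)[C@H](C)[C@@H](O[Si](C)(C)C(C)(C)C)C=C(C)C)[C@@H](OCc1ccc(OC)cc1)C=C
F5 | step 3 | (Z)-trimethylsilyl ketene acetal of 5 (methyl cis to O–Si) | C/C=C(\O[Si](C)(C)C)OC/C=C(C)\C#C[Si](C)(C)C
F6 | step 3 | racemic trimethylsilyl (2RS,3RS)-2,3-dimethyl-3-[(trimethylsilyl)ethynyl]pent-4-enoate, drawn as the (2S,3S) form | C=C[C@](C)(C#C[Si](C)(C)C)[C@H](C)C(=O)O[Si](C)(C)C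
F7 | step 3 | (2R,3R)-2,3-dimethyl-3-[(trimethylsilyl)ethynyl]pent-4-enoic acid | C=C[C@@](C)(C#C[Si](C)(C)C)[C@@H](C)C(=O)O
F8 | step 3 | (4S)-4-benzyl-3-[(2S,3S)-2,3-dimethyl-3-[(trimethylsilyl)ethynyl]pent-4-enoyl]oxazolidin-2-one | C=C[C@](C)(C#C[Si](C)(C)C)[C@H](C)C(=O)N1[C@@H](Cc2ccccc2)COC1=O
F9 | step 3 | (4S)-4-benzyl-3-[(2R,3R)-2,3-dimethyl-3-[(trimethylsilyl)ethynyl]pent-4-enoyl]oxazolidin-2-one | C=C[C@@](C)(C#C[Si](C)(C)C)[C@@H](C)C(=O)N1[C@@H](Cc2ccccc2)COC1=O
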